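The data were computed with constants of no real substance; noise was put on by code.

A small charge of electrophile, as in the red run, is down to 0.6% after 0.250 d, while the larger charge of the grey run still holds 52.0% then, and its target falls as it goes on.

| flask | electrophile | nucleophile | free base | remark | time |
|---|---|---|---|---|---|
| red | 0.15 M | 0.45 M | 0.33 M | run made earlier |  |
| grey | 0.60 M | 0.45 M | 0.33 M | run made earlier |  |
| flask | 0.30 M | 0.450 M | 0.330 M |  | 8.0 d |

- red (time / d: electrophile / %, target / %): 0.250: 0.6, 97.7; 0.833: 1.6, 98.4; 1.25: 0, 99.1; 2.08: 0.3, 98.7; 3.00: 0.1, 100.0; 4.00: 0.6, 99.3; 5.00: 0.1, 98.7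
- grey (time / d: electrophile / %, target / %): 0.250: 52.0, 30.9; 0.833: 40.0, 23.0; 1.25: 32.4, 17.9; 2.08: 23.8, 15.3; 3.00: 17.0, 12.4; 4.00: 11.8, 10.5; 5.00: 8.1, 10.8

(each reading ± 1 percentage point)

- part of the electrophile that has reacted at 8.0 d
- share of the unused nucleophile that is free and not bound as protonated nucleophile, at 8.0 d

So we turn the question round: what must be true for electrophile to survive in the flask? We read each reacted electrophile as costing two nucleophile, one to react and one to take up the acid. We call the cover the nucleophile charged over twice the electrophile charged: 0.750 in the flask, 1.50 in red, 0.375 in grey. The red run, with a cover above one, reads 98.7% target at 5.00 d. Here a quarter is uncovered. It goes on to target, and each side product holds two, so we expect side product near 50.0%.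

The grey tail falls at 0.391 /d, which over its mean target reads as 3.13 /M/d. Electrophile and target fall together, so we estimate target in the flask near 0.150 M once the covered part has reacted. At that target we estimate that electrophile decays at 0.469 /d, reckoned as a simple exponential. Survival to 8.0 d would need a rate below 0.125 /d, and our estimate is higher, so we estimate that 0.585% of the charge remains.

The forecast gives 99.3% and 0.5%, the second, in its words, “this is a guess”.

The flask gives 99.2% and 27.4%, the second well above the forecast.

    electrophile + nucleophile ⇌ acid set free + target (K = 0.280, k = 0.00270 /M/s)
    nucleophile + acid set free ⇌ protonated nucleophile, settled at all times (K = 11000 /M)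
    acid set free + free base ⇌ salt of the base (K = 22000 /M, k = 0.00140 /M/s)
    electrophile + target → side product (k = 3.00 × 10⁻⁵ /M/s)
    free base ⇌ dormant form (K = 1.10, k = 2.40 × 10⁻⁵ /s)

Side product in the flask holds 43.3% against our 50.0%, electrophile left stands at 0.79% against our 0.585%, and the neighbour flask, with 0.77 M of nucleophile and a cover of 1.28, holds 3.96% side product. The flask has not come to rest: at 80.0 d the reacted part reaches 99.9%, side product 53.5%, and salt of the base rises from 0.0746 M to 0.123 M. Protonated nucleophile falls from 0.158 M to 0.0968 M, and the free share of unused nucleophile climbs to 58.0%.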